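The route rests on cutting C1–C2 of the seven-membered ring C1–C2–C3–C11–C10–C7–C8 and re-expanding the cyclopentane C3–C11–C12–C13–C14 to a 2-diazocyclohexanone (numbering defined below). The feature exploited is that cyclopentane carbon C3 bears the acyl carbon C2 beside methine C11, the mark of a Wolff-contracted cyclohexanone, while C1 lies alpha to the C9 ketone of ring B. In one operation violet light contracts the ring and the ketene acylates the ring B silyl enol ether at C1, closing the seven-membered ring and leaving a silyl enol ether on C2=C3 for the last closure. The precursor is the geranylated ring B phenyl keto ester, as its C9 silyl enol ether, tied through C10 to the diazoketone.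

Key step: step 16

Numbering (target cage, used for all intermediates): C1 is the bridgehead that carries the benzoyl group; C2, C3 and C4 are the diketone bridge with quaternary C3 in the middle; C5 is the geranyl bridgehead; C6 (CH2), C7 (CH) and C8 (CMe2) complete ring B; C9 is the one-carbon keto bridge; C10 (CH2) and C11 (CH) tie C7 to C3; C12 (CMe2), C13 and C14 (CH2) complete the cyclopentane. Ring A is C1–C2–C3–C4–C5–C9 and ring B is C1–C8–C7–C6–C5–C9. Geranyl is (2E)-3,7-dimethylocta-2,6-dien-1-yl.

Remark: enone 15 and alcohol 16 are drawn as Z isomers; an E isomer or a mixture would converge in step 9, where C10 becomes a methylene group.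

Remark: the key step is planned to give the O2 silyl enol ether 30 (C2=C3) and not the C1-enolised 1,3-diketone, because C1 must be sp3 for ring A to close. A tert-butyldimethylsilyl (TBS) group is therefore used in the precursor so that this enol ether can be handled.

Step 1
Reactants: 1 3,3-dimethylglutaric anhydride
Product: 2 5-methoxy-3,3-dimethyl-5-oxopentanoic acid
Conditions: MeOH, reflux
Reagents that add atoms: methanol (CO)
Why: Alcoholysis of a symmetrical cyclic anhydride can give only this half ester, and no stereocenter is formed.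

Step 2
Reactants: 2 5-methoxy-3,3-dimethyl-5-oxopentanoic acid; 3 (R)-4-benzyl-1,3-oxazolidin-2-one
Product: 5 methyl 5-[(4R)-4-benzyl-2-oxo-1,3-oxazolidin-3-yl]-3,3-dimethyl-5-oxopentanoate, via mixed pivalic anhydride 4 (not isolated)
Conditions: PivCl, Et3N, THF, −20 °C; then 3, LiCl, rt
Reagents that add atoms: none
Why: N-Acylation of the Evans oxazolidinone through the mixed anhydride should occur at the less hindered acyl carbon; the only stereocenter is the one the auxiliary brings.

Step 3
Reactants: 5 methyl 5-[(4R)-4-benzyl-2-oxo-1,3-oxazolidin-3-yl]-3,3-dimethyl-5-oxopentanoate; 6 tert-butyl acrylate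
Product: 8 1-tert-butyl 7-methyl (4R)-4-{[(4R)-4-benzyl-2-oxo-1,3-oxazolidin-3-yl]carbonyl}-5,5-dimethylheptanedioate, via titanium enolate 7 (not isolated)
Conditions: TiCl3(OiPr), iPr2NEt, CH2Cl2, 0 °C; then 6
Reagents that add atoms: none
Why: Evans auxiliary-controlled Michael addition: the chelated Z titanium enolate is shielded on one face by the benzyl group, so the acrylate should add to the other face and set C7 (R).

Step 4
Reactants: 8 1-tert-butyl 7-methyl (4R)-4-{[(4R)-4-benzyl-2-oxo-1,3-oxazolidin-3-yl]carbonyl}-5,5-dimethylheptanedioate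
Product: 9 1-tert-butyl 7-methyl (4R)-4-[(ethylsulfanyl)carbonyl]-5,5-dimethylheptanedioate
Conditions: EtSH, n-BuLi, THF, 0 °C
Reagents that add atoms: ethanethiol (CCS)
Why: Transthioesterification of the N-acyl oxazolidinone by lithium ethanethiolate should take place at the exocyclic carbonyl only, leaving both carboxylic esters and C7 untouched.

Step 5
Reactants: 9 1-tert-butyl 7-methyl (4R)-4-[(ethylsulfanyl)carbonyl]-5,5-dimethylheptanedioate
Product: 10 1-tert-butyl 7-methyl (4R)-4-formyl-5,5-dimethylheptanedioate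
Conditions: Et3SiH, Pd/C (10 mol %), acetone, rt
Reagents that add atoms: none
Why: Fukuyama reduction stops at the aldehyde under neutral conditions, so the alpha center C7 should not epimerise and the esters survive.

Step 6
Reactants: 11 3-methylcyclohex-2-en-1-one; 10 1-tert-butyl 7-methyl (4R)-4-formyl-5,5-dimethylheptanedioate
Product: 13 aldol adduct 1-tert-butyl 7-methyl (4R)-4-[hydroxy(2,2-dimethyl-6-oxocyclohexyl)methyl]-5,5-dimethylheptanedioate (epimers at C10 and C11), via bromomagnesium enolate 12 (not isolated)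
Conditions: MeMgBr, CuBr·SMe2 (5 mol %), THF, −30 °C; then 10, −78 °C
Reagents that add atoms: methylmagnesium bromide (C[Mg]Br)
Why: Copper-catalysed conjugate methylation gives the enolate regiospecifically at C11 and its aldol addition to 10 forms C10–C11; the C10 and C11 centers are left uncontrolled because step 7 erases them and step 9 sets C11 anew.

Step 7
Reactants: 13 aldol adduct (epimers at C10 and C11)
Product: 15 1-tert-butyl 7-methyl 4-[(Z)-(2,2-dimethyl-6-oxocyclohexylidene)methyl]-5,5-dimethylheptanedioate (C7 as in 10), via C10 mesylate 14 (not isolated)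
Conditions: MsCl, Et3N, CH2Cl2, 0 °C; then DBU, rt
Reagents that add atoms: none
Why: Mesylation and E1cB elimination should give the exocyclic enone, with the C7 branch turned toward the carbonyl and away from the C12 methyl groups; C7 is not alpha to the ketone and is kept.

Step 8
Reactants: 15 1-tert-butyl 7-methyl 4-[(Z)-(2,2-dimethyl-6-oxocyclohexylidene)methyl]-5,5-dimethylheptanedioate
Product: 16 1-tert-butyl 7-methyl 4-{(Z)-[(6R)-6-hydroxy-2,2-dimethylcyclohexylidene]methyl}-5,5-dimethylheptanedioate (C7 as in 10)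
Conditions: (S)-2-methyl-CBS-oxazaborolidine (20 mol %), catecholborane, PhMe, −78 °C
Reagents that add atoms: none
Why: Corey–Bakshi–Shibata reduction: the catalyst binds the carbonyl lone pair on the side of the small C3 methylene, so hydride should add to one face and give the (R) carbinol at C2 under catalyst control, whatever the remote C7 center.

Step 9
Reactants: 16 1-tert-butyl 7-methyl 4-{(Z)-[(6R)-6-hydroxy-2,2-dimethylcyclohexylidene]methyl}-5,5-dimethylheptanedioate
Product: 17 1-tert-butyl 7-methyl 4-{[(1R,6R)-6-hydroxy-2,2-dimethylcyclohexyl]methyl}-5,5-dimethylheptanedioate (C7 as in 10)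
Conditions: H2 (1 atm), [Ir(cod)(PCy3)(py)]PF6 (5 mol %), CH2Cl2, rt
Reagents that add atoms: none
Why: Hydroxyl-directed hydrogenation with Crabtree's catalyst delivers hydrogen to the alkene face syn to the C2 hydroxyl, which should place H on C11 cis to OH and so fix C11 (R) against C7.

Step 10
Reactants: 17 1-tert-butyl 7-methyl 4-{[(1R,6R)-6-hydroxy-2,2-dimethylcyclohexyl]methyl}-5,5-dimethylheptanedioate
Product: 18 tert-butyl 5-{[(1R,6R)-6-hydroxy-2,2-dimethylcyclohexyl]methyl}-4,4-dimethyl-2-oxocyclohexane-1-carboxylate (ring B; C5 epimers and enol; C7 as in 10)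
Conditions: KOtBu, THF, 0 °C → rt
Reagents that add atoms: none
Why: Dieckmann condensation: the C5 enolate of the tert-butyl ester closes ring B on the methyl ester C9, whereas the converse closure would have to attack the unreactive tert-butyl ester; C11 cannot enolise because C2 is still an alcohol.

Step 11
Reactants: 18 tert-butyl ring B keto ester
Product: 20 phenyl 5-{[(1R,6R)-6-hydroxy-2,2-dimethylcyclohexyl]methyl}-4,4-dimethyl-2-oxocyclohexane-1-carboxylate (C5 epimers and enol), via acylketene 19 (not isolated)
Conditions: PhOH (20 equiv), PhMe, 110 °C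
Reagents that add atoms: phenol (Oc1ccccc1)
Why: Thermal ester exchange of an enolisable beta-keto tert-butyl ester through its acylketene, which the large excess of phenol should capture ahead of the hindered secondary alcohol; the aryl ester is wanted as the acyl donor of step 17.

Step 12
Reactants: 20 phenyl ring B keto ester; 21 geranyl bromide
Product: 22 phenyl 1-geranyl-5-{[(1R,6R)-6-hydroxy-2,2-dimethylcyclohexyl]methyl}-4,4-dimethyl-2-oxocyclohexane-1-carboxylate (geranyl trans and ester cis to the C7 side chain; C5 and C7 as in the target)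
Conditions: 21, K2CO3, acetone, rt
Reagents that add atoms: none
Why: C-Alkylation of the beta-keto ester enolate by an allylic bromide; axial attack on the face free of the axial C8 methyl group and anti to the equatorial C7 side chain should put geranyl trans to C10 and set quaternary C5.

Step 13
Reactants: 22 geranylated phenyl keto ester with C2 alcohol
Product: 23 phenyl 1-geranyl-5-{[(1R)-2,2-dimethyl-6-oxocyclohexyl]methyl}-4,4-dimethyl-2-oxocyclohexane-1-carboxylate (C5 and C7 as in the target)
Conditions: Dess–Martin periodinane, CH2Cl2, rt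
Reagents that add atoms: none
Why: Dess–Martin oxidation under nonbasic conditions should give the C2 ketone without enolising the hindered C11 methine.

Step 14
Reactants: 23 C2, C9 diketone
Product: 26 phenyl 1-geranyl-5-{[(1R)-5-diazo-2,2-dimethyl-6-oxocyclohexyl]methyl}-4,4-dimethyl-2-oxocyclohexane-1-carboxylate (diazo on C3), via lithium enolate 24 (not isolated), via trifluoroacetyl ketone 25 (not isolated)
Conditions: LiN(SiMe3)2, THF, −78 °C; CF3CO2CH2CF3; then MsN3, Et3N, H2O, MeCN, rt
Reagents that add atoms: methanesulfonyl azide (CS(=O)(=O)N=[N+]=[N-])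
Why: Detrifluoroacetylative diazo transfer (Regitz type): the amide base should remove the unhindered C3 methylene proton in preference to the neopentyl C1 and tertiary C11 protons, and the activated diketone then accepts N2 from the sulfonyl azide.

Step 15
Reactants: 26 C3 diazo ketone
Product: 28 key-step precursor, the C9 TBS enol ether (C1=C9) of 26, via potassium enolate 27 (not isolated)
Conditions: KN(SiMe3)2, THF, −78 °C; then TBSOTf
Reagents that add atoms: tert-butyldimethylsilyl trifluoromethanesulfonate (CC(C)(C)[Si](C)(C)OS(=O)(=O)C(F)(F)F)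
Why: Kinetic enolisation and O-silylation: the C9 ketone can enolise only toward C1 (C5 is fully substituted) and its methylene should be deprotonated faster than the tertiary C11 methine; any C11 enolate would be trapped as its silyl ether and not returned as the epimer.

Step 16
Reactants: 28 C9 TBS enol ether with C3 diazo ketone
Product: 30 tricyclic C2=C3 TBS enol ether (ring B C9 ketone, seven-membered ring C1–C2–C3–C11–C10–C7–C8, cyclopentane C3–C11–C12–C13–C14, phenyl ester and geranyl on C5, C1–H), via cyclopentylidene ketene 29 (not isolated)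
Conditions: hν (405 nm LED), PhMe (0.005 M), 20 °C; then 60 °C
Reagents that add atoms: none
Why: Proposed new method: excitation of the cyclic diazoketone expels N2 with a concerted 1,2-shift of C11 from C2 to C3 (photochemical Wolff ring contraction, known for 2-diazocyclohexanones), and ketene 29 is then attacked at C2 by C1 of the silyl enol ether, directly or through a siloxycyclobutanone that opens in retro-aldol fashion, with silyl transfer from O9 to O2; the closest known reactions are C-acylation and [2+2] addition of silyl enol ethers with ketenes, which have not been run intramolecularly on a photogenerated ketene. The cyclopentane forms by ring contraction (new C3–C11 bond) and the seven-membered ring by 7-exo-dig attack of the endocyclic enol ether on the ketene carbonyl carbon. C11 shifts with retention, and the new center C1 is fixed by the tether, since a ketene hanging from C7 can reach only the syn face of ring B. The step needs rearrangement to outrun carbene chemistry and needs acylation at one carbon only: the ring holds C=O and C=N2 syn, which favours the concerted shift and spares the geranyl double bonds, the enol ether can react only through C1, and 405 nm light is not absorbed by the phenyl ester. High dilution should suppress ketene dimerisation, warming opens any cyclobutanone, and the TBS group keeps the C2=C3 enol ether intact with C1 still sp3.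

Step 17
Reactants: 30 tricyclic C2=C3 TBS enol ether
Product: 32 cage trione with C1–H (ring A closed; C3 quaternary), via tetrabutylammonium enolate 31 (not isolated)
Conditions: Bu4N[Ph3SiF2], THF, −40 → 0 °C
Reagents that add atoms: none
Why: Fluoride cleavage of the silyl enol ether releases the enolate regiospecifically at C3, which should close ring A by intramolecular Claisen (Dieckmann-type) acylation on the phenyl ester with loss of phenoxide; C3 is set by the cage, since only its face syn to C4 can bond.

Step 18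
Reactants: 32 cage trione with C1–H
Product: 34 target CNP0168637.1, via bridgehead lithium compound 33 (not isolated)
Conditions: lithium 2,2,6,6-tetramethylpiperidide, THF, −78 °C; then PhCOCl, −78 → 0 °C
Reagents that add atoms: benzoyl chloride (O=C(Cl)c1ccccc1)
Why: Bridgehead metalation and C-acylation, as practised on bicyclo[3.3.1]nonane-2,4,9-trione cores: C1–H is the only proton alpha to a carbonyl, O-acylation would need an anti-Bredt enol, and the benzoyl group should enter with retention.

Compound list
1 | 3,3-dimethylglutaric anhydride | O=C1CC(C)(C)CC(=O)O1 | starting material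
2 | 5-methoxy-3,3-dimethyl-5-oxopentanoic acid | COC(=O)CC(C)(C)CC(=O)O | intermediate
3 | (R)-4-benzyl-1,3-oxazolidin-2-one | O=C1N[C@H](Cc2ccccc2)CO1 | starting material
4 | mixed anhydride of 2 with pivalic acid | COC(=O)CC(C)(C)CC(=O)OC(=O)C(C)(C)C | intermediate
5 | methyl 5-[(4R)-4-benzyl-2-oxo-1,3-oxazolidin-3-yl]-3,3-dimethyl-5-oxopentanoate | COC(=O)CC(C)(C)CC(=O)N1[C@H](Cc2ccccc2)COC1=O | intermediate
6 | tert-butyl acrylate | C=CC(=O)OC(C)(C)C | starting material
7 | Z titanium enolate of 5 | COC(=O)CC(C)(C)/C=C(\O[Ti](Cl)(Cl)OC(C)C)N1[C@H](Cc2ccccc2)COC1=O | intermediate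
8 | 1-tert-butyl 7-methyl (4R)-4-{[(4R)-4-benzyl-2-oxo-1,3-oxazolidin-3-yl]carbonyl}-5,5-dimethylheptanedioate | COC(=O)CC(C)(C)[C@@H](CCC(=O)OC(C)(C)C)C(=O)N1[C@H](Cc2ccccc2)COC1=O | intermediate
9 | 1-tert-butyl 7-methyl (4R)-4-[(ethylsulfanyl)carbonyl]-5,5-dimethylheptanedioate | CCSC(=O)[C@H](CCC(=O)OC(C)(C)C)C(C)(C)CC(=O)OC | intermediate
10 | 1-tert-butyl 7-methyl (4R)-4-formyl-5,5-dimethylheptanedioate | O=C[C@H](CCC(=O)OC(C)(C)C)C(C)(C)CC(=O)OC | intermediate
11 | 3-methylcyclohex-2-en-1-one | CC1=CC(=O)CCC1 | starting material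
12 | bromomagnesium enolate of 3,3-dimethylcyclohexanone (C2=C11) | CC1(C)CCCC(O[Mg]Br)=C1 | intermediate
13 | aldol adduct, 1-tert-butyl 7-methyl (4R)-4-[hydroxy(2,2-dimethyl-6-oxocyclohexyl)methyl]-5,5-dimethylheptanedioate, epimers at C10 and C11 | COC(=O)CC(C)(C)[C@@H](CCC(=O)OC(C)(C)C)C(O)C1C(=O)CCCC1(C)C | intermediate
14 | C10 mesylate of 13 | COC(=O)CC(C)(C)[C@@H](CCC(=O)OC(C)(C)C)C(OS(C)(=O)=O)C1C(=O)CCCC1(C)C | intermediate
15 | 1-tert-butyl 7-methyl 4-[(Z)-(2,2-dimethyl-6-oxocyclohexylidene)methyl]-5,5-dimethylheptanedioate, C7 as in 10 | COC(=O)CC(C)(C)[C@@H](CCC(=O)OC(C)(C)C)/C=C1\C(=O)CCCC1(C)C | intermediate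
16 | 1-tert-butyl 7-methyl 4-{(Z)-[(6R)-6-hydroxy-2,2-dimethylcyclohexylidene]methyl}-5,5-dimethylheptanedioate, C7 as in 10 | COC(=O)CC(C)(C)[C@@H](CCC(=O)OC(C)(C)C)/C=C1\[C@H](O)CCCC1(C)C | intermediate
17 | 1-tert-butyl 7-methyl 4-{[(1R,6R)-6-hydroxy-2,2-dimethylcyclohexyl]methyl}-5,5-dimethylheptanedioate, C7 as in 10 | COC(=O)CC(C)(C)[C@@H](CCC(=O)OC(C)(C)C)C[C@H]1[C@H](O)CCCC1(C)C | intermediate
18 | tert-butyl 5-{[(1R,6R)-6-hydroxy-2,2-dimethylcyclohexyl]methyl}-4,4-dimethyl-2-oxocyclohexane-1-carboxylate, C5 epimers | CC(C)(C)OC(=O)C1C[C@@H](C[C@H]2[C@H](O)CCCC2(C)C)C(C)(C)CC1=O | intermediate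
19 | acylketene from 18 (C4=C5) | O=C=C1C[C@@H](C[C@H]2[C@H](O)CCCC2(C)C)C(C)(C)CC1=O | intermediate
20 | phenyl 5-{[(1R,6R)-6-hydroxy-2,2-dimethylcyclohexyl]methyl}-4,4-dimethyl-2-oxocyclohexane-1-carboxylate, C5 epimers | O=C(Oc1ccccc1)C1C[C@@H](C[C@H]2[C@H](O)CCCC2(C)C)C(C)(C)CC1=O | intermediate
21 | geranyl bromide | CC(C)=CCC/C(C)=C/CBr | starting material
22 | phenyl 1-geranyl-5-{[(1R,6R)-6-hydroxy-2,2-dimethylcyclohexyl]methyl}-4,4-dimethyl-2-oxocyclohexane-1-carboxylate, geranyl trans to the C7 side chain | CC(C)=CCC/C(C)=C/C[C@]1(C(=O)Oc2ccccc2)C[C@@H](C[C@H]2[C@H](O)CCCC2(C)C)C(C)(C)CC1=O | intermediate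
23 | phenyl 1-geranyl-5-{[(1R)-2,2-dimethyl-6-oxocyclohexyl]methyl}-4,4-dimethyl-2-oxocyclohexane-1-carboxylate | CC(C)=CCC/C(C)=C/C[C@]1(C(=O)Oc2ccccc2)C[C@@H](C[C@@H]2C(C)(C)CCCC2=O)C(C)(C)CC1=O | intermediate
24 | lithium C2=C3 enolate of 23 | CC(C)=CCC/C(C)=C/C[C@]1(C(=O)Oc2ccccc2)C[C@@H](C[C@@H]2C(C)(C)CCC=C2O[Li])C(C)(C)CC1=O | intermediate
25 | C3 trifluoroacetyl derivative of 23 | CC(C)=CCC/C(C)=C/C[C@]1(C(=O)Oc2ccccc2)C[C@@H](C[C@@H]2C(C)(C)CCC(C(=O)C(F)(F)F)C2=O)C(C)(C)CC1=O | intermediate
26 | phenyl 1-geranyl-5-{[(1R)-5-diazo-2,2-dimethyl-6-oxocyclohexyl]methyl}-4,4-dimethyl-2-oxocyclohexane-1-carboxylate | CC(C)=CCC/C(C)=C/C[C@]1(C(=O)Oc2ccccc2)C[C@@H](C[C@@H]2C(C)(C)CCC(=[N+]=[N-])C2=O)C(C)(C)CC1=O | intermediate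
27 | potassium C9=C1 enolate of 26 | CC(C)=CCC/C(C)=C/C[C@]1(C(=O)Oc2ccccc2)C[C@@H](C[C@@H]2C(C)(C)CCC(=[N+]=[N-])C2=O)C(C)(C)C=C1O[K] | intermediate
28 | key-step precursor, C9 TBS enol ether of 26 | CC(C)=CCC/C(C)=C/C[C@]1(C(=O)Oc2ccccc2)C[C@@H](C[C@@H]2C(C)(C)CCC(=[N+]=[N-])C2=O)C(C)(C)C=C1O[Si](C)(C)C(C)(C)C | intermediate
29 | cyclopentylidene ketene (C3=C2=O) with the C9 TBS enol ether | CC(C)=CCC/C(C)=C/C[C@]1(C(=O)Oc2ccccc2)C[C@@H](C[C@@H]2C(C)(C)CCC2=C=O)C(C)(C)C=C1O[Si](C)(C)C(C)(C)C | intermediate
30 | key-step product, tricyclic C2=C3 TBS enol ether with C9 ketone, C1–H and C5 phenyl ester | CC(C)=CCC/C(C)=C/C[C@]1(C(=O)Oc2ccccc2)C[C@H]3C[C@@H]4C(C)(C)CCC4=C(O[Si](C)(C)C(C)(C)C)[C@@H](C1=O)C3(C)C | intermediate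
31 | tetrabutylammonium C2=C3 enolate from 30 | CC(C)=CCC/C(C)=C/C[C@]1(C(=O)Oc2ccccc2)C[C@H]3C[C@@H]4C(C)(C)CCC4=C([O-])[C@@H](C1=O)C3(C)C.CCCC[N+](CCCC)(CCCC)CCCC | intermediate
32 | cage trione, the target without its benzoyl group (C1–H) | CC(C)=CCC/C(C)=C/C[C@@]12C[C@H]3C[C@@H]4C(C)(C)CC[C@]4(C1=O)C(=O)[C@@H](C2=O)C3(C)C | intermediate
33 | C1 bridgehead lithium derivative of 32 | CC(C)=CCC/C(C)=C/C[C@@]12C[C@H]3C[C@@H]4C(C)(C)CC[C@]4(C1=O)C(=O)[C@@]([Li])(C2=O)C3(C)C | intermediate
34 | CNP0168637.1 | CC(C)=CCC/C(C)=C/C[C@@]12C[C@H]3C[C@@H]4C(C)(C)CC[C@]4(C1=O)C(=O)[C@@](C(=O)c1ccccc1)(C2=O)C3(C)C | target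

Total steps: 18. Longest linear sequence: 18 steps (1 to 34); compounds 3, 6, 11 and 21 enter as bought.

Steps most likely to fail

Step 16. The photogenerated ketene may dimerise or be hydrolysed before the hindered enol ether carbon C1 attacks it, or the excited diazoketone may undergo hydrogen shift or carbene insertion instead of ring contraction. The fallback uses known chemistry and reverses the order of the two acylations. It sets out from 28: irradiation at 405 nm in the presence of ethanethiol should give the ring-contracted S-ethyl thioester F1 (Wolff rearrangement with thiol capture). LiN(SiMe3)2 then forms the thioester enolate at C3, the only acidic C–H while C9 is masked, and Claisen condensation on the phenyl ester closes C3–C4 to the seven-membered keto thioester F2. Bu4N[Ph3SiF2] finally releases the C9 enolate, whose carbon C1 attacks the thioester C2 (Dieckmann closure of ring A). The route is rejoined at 32.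

Step 17. Proton transfer to the fluoride-generated enolate, or plain desilylation, may outrun attack on the hindered phenyl ester, so that the C1-enolised diketone accumulates. The fallback sets out from 30: deliberate desilylation (HF·pyridine, THF) to the enolised 1,3-diketone F3, then LiN(iPr)2 (2.5 equiv, THF, −78 → 0 °C). The diketonate is deprotonated a second time at C3 and this more basic carbon is acylated by the phenyl ester, a dianion gamma-acylation of a 1,3-diketone. The route is rejoined at 32.

Step 18. The lithium amide may add to or reduce a cage ketone, or the cage may open by retro-Claisen attack, before the poorly acidic bridgehead proton is removed. The fallback puts the benzoyl group on C1 before the cage is closed. It sets out from 30: LiN(iPr)2 removes the C1 proton, the only one alpha to C9, and benzaldehyde gives the aldol adduct F4. Dess–Martin oxidation gives the C1 benzoyl ketone F5, and fluoride-triggered closure as in step 17 leads directly to 34.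

Further compounds
F1 | step 16 | ring-contracted S-ethyl thioester (C2 thioester on C3) with the C9 TBS enol ether and C5 phenyl ester | CC(C)=CCC/C(C)=C/C[C@]1(C(=O)Oc2ccccc2)C[C@@H](C[C@@H]2C(C)(C)CCC2C(=O)SCC)C(C)(C)C=C1O[Si](C)(C)C(C)(C)C
F2 | step 16 | seven-membered keto thioester (C3–C4 closed, C3 quaternary) with the C9 TBS enol ether | CC(C)=CCC/C(C)=C/C[C@@]12C[C@@H](C[C@@H]3C(C)(C)CC[C@]3(C1=O)C(=O)SCC)C(C)(C)C=C2O[Si](C)(C)C(C)(C)C
F3 | step 17 | tricyclic C1-enolised 1,3-diketone with the C5 phenyl ester | CC(C)=CCC/C(C)=C/C[C@]1(C(=O)Oc2ccccc2)C[C@H]3C[C@@H]4C(C)(C)CC[C@@H]4C(O)=C(C1=O)C3(C)C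
F4 | step 18 | C1 hydroxy(phenyl)methyl aldol adduct of 30 (carbinol epimers) | CC(C)=CCC/C(C)=C/C[C@]1(C(=O)Oc2ccccc2)C[C@H]3C[C@@H]4C(C)(C)CCC4=C(O[Si](C)(C)C(C)(C)C)[C@@](C(O)c2ccccc2)(C1=O)C3(C)C
F5 | step 18 | C1 benzoyl derivative of 30 | CC(C)=CCC/C(C)=C/C[C@]1(C(=O)Oc2ccccc2)C[C@H]3C[C@@H]4C(C)(C)CCC4=C(O[Si](C)(C)C(C)(C)C)[C@@](C(=O)c2ccccc2)(C1=O)C3(C)C
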